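**Retrosynthetic overview**
- Feature: ring A of the indenone (C3a, C4, C5, C6, C7, C7a) carries the C4 formyl and the C7 methyl para to each other across an unsubstituted C5–C6 edge. It is fused through C3a/C7a to the β/α carbons of the five-membered enone ring B. An isoprene-like diene C6=C7(CH3)–C7a=C3a and propynal as C4≡C5 leave exactly this pattern.
- The C2=C3 bond is traced back to a C3 tertiary carbinol (loss of water, last step), and aromatic ring A to its 1,4-cyclohexadiene (loss of H2). Oxidation comes first, because early water loss would let the adduct tautomerise to the indanone oxidation level.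
- Key cut: C3a–C4 and C5–C6 by Diels–Alder reaction, giving a 4-hydroxy-2-isopropenylcyclopentenone and propynal.
- The diene comes from a base-free Stille coupling on the 2-iodoenone. Ring B, with C1=O, the C2 azulenyl and C3(CH3)(OH) in place, comes from a Piancatelli rearrangement of guaiazulen-3-yl(5-methylfuran-2-yl)methanol, which is made from formylated guaiazulene and lithiated 2-methylfuran.
- Ring order: azulene (bought), then ring B (4π closure), then ring A ([4+2], afterwards aromatised).

Key step: step 6

Assumption: the target has no stereocentre, so every sp3 intermediate is racemic. The SMILES show one enantiomer, kept in one consistent series from 7 to 13. The trans OH/azulenyl relation in 7 is assigned by analogy with the parent rearrangement and has no consequence for 14.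
Assumption: propynal is bought as a stabilised solution and flash-distilled before use. "Guaiazulen-3-yl" means 5-isopropyl-3,8-dimethylazulen-1-yl.

**Step 1**
Reactants: 1 guaiazulene
Product: 3 guaiazulene-3-carbaldehyde, via N,N-dimethyliminium dichlorophosphate 2 (not isolated)
Conditions: POCl3 (1.1 equiv), DMF, 0 °C → rt; then 2 M aq NaOH, 0 °C
Reagents that add atoms: N,N-dimethylformamide, CN(C)C=O; water, O
Why: Vilsmeier–Haack formylation, in which C3 is the only free position of the electron-rich five-membered ring (C1 bears methyl), so the chloroiminium ion attacks there and the iminium salt hydrolyses to the aldehyde on basic work-up; no stereocentre is formed.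

**Step 2**
Reactants: 3 guaiazulene-3-carbaldehyde; 4 2-methylfuran
Product: 6 rac-(guaiazulen-3-yl)(5-methylfuran-2-yl)methanol, via 5-methyl-2-furyllithium 5 (not isolated)
Conditions: 4 (1.3 equiv), n-BuLi (1.2 equiv), THF, 0 °C → rt; then 3, −78 °C; H2O quench; crude 6 used at once
Reagents that add atoms: none
Why: α-lithiation of 2-methylfuran at its free C5 followed by 1,2-addition of the heteroaryllithium to the aldehyde, which at −78 °C should outrun deprotonation of the acidic azulene C4 methyl and addition to the seven-membered ring; the carbinol centre forms racemic and is re-set in step 3.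

**Step 3**
Reactants: 6 rac-(guaiazulen-3-yl)(5-methylfuran-2-yl)methanol
Product: 7 rac-(4R,5S)-5-(guaiazulen-3-yl)-4-hydroxy-4-methylcyclopent-2-en-1-one (OH trans to azulenyl)
Conditions: Dy(OTf)3 (10 mol %), t-BuOH/H2O (5:1), 70 °C, Ar, dark
Reagents that add atoms: water, O
Why: Piancatelli rearrangement, a known reaction of 5-methylfuryl aryl carbinols, in which the Lewis acid ionises the carbinol, water adds at the methyl-bearing furan C5, the hemiketal opens to a 1,4-dihydroxypentadienyl cation, and conrotatory 4π electrocyclisation closes ring B with azulenyl and hydroxyl both outward on the termini, which sets C4 and C5 together as the trans racemate.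

**Step 4**
Reactants: 7 rac-(4R,5S)-5-(guaiazulen-3-yl)-4-hydroxy-4-methylcyclopent-2-en-1-one
Product: 8 rac-(4S,5S)-5-(guaiazulen-3-yl)-4-hydroxy-2-iodo-4-methylcyclopent-2-en-1-one (same spatial arrangement as 7)
Conditions: I2 (1.5 equiv), pyridine/CH2Cl2 (1:1), 0 °C → rt, dark
Reagents that add atoms: iodine, II
Why: α-iodination of an enone by the Baylis–Hillman-type sequence (pyridine adds at C3, the enolate is iodinated at C2, pyridine leaves), which is known for 4,4-disubstituted cyclopentenones; pyridine is too weak a base at this temperature to enolise C5 and expel the C4 hydroxyl, both nucleophilic azulene positions are blocked, and C4/C5 are untouched.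

**Step 5**
Reactants: 8 rac-(4S,5S)-5-(guaiazulen-3-yl)-4-hydroxy-2-iodo-4-methylcyclopent-2-en-1-one; 9 tributyl(prop-1-en-2-yl)stannane
Product: 10 rac-(4R,5S)-5-(guaiazulen-3-yl)-4-hydroxy-4-methyl-2-(prop-1-en-2-yl)cyclopent-2-en-1-one (OH trans to azulenyl)
Conditions: Pd2(dba)3 (2.5 mol %), AsPh3 (10 mol %), CuI (10 mol %), NMP, rt → 40 °C, Ar; 10 used promptly
Reagents that add atoms: none
Why: Stille coupling of a 2-iodoenone with an alkenylstannane under AsPh3/CuI acceleration, preferred to a boronate coupling because it needs no base, so the base-labile 4-hydroxy-5-aryl enone should neither lose water to a cyclopentadienone nor transpose its hydroxyl; the tertiary alcohol, the azulene and both stereocentres are inert to zerovalent palladium.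

**Step 6**
Reactants: 10 rac-(4R,5S)-5-(guaiazulen-3-yl)-4-hydroxy-4-methyl-2-(prop-1-en-2-yl)cyclopent-2-en-1-one; 11 propynal
Product: 12 rac-(2S,3R,3aR)-2-(guaiazulen-3-yl)-3-hydroxy-3,7-dimethyl-1-oxo-2,3,3a,6-tetrahydro-1H-indene-4-carbaldehyde
Conditions: 11 (8 equiv), BHT (5 mol %), toluene (0.2 M), sealed tube, 90 °C, Ar, dark
Reagents that add atoms: none
Why: The step is a concerted but asynchronous suprafacial [4+2] cycloaddition of the s-cis cross-conjugated diene C6=C7(CH3)–C7a=C3a of 10 with the triple bond C4≡C5 of 11, and its closest known relative is the Diels–Alder benzannulation of 2-alkenylcycloalk-2-enones with acetylenic dienophiles followed by aromatisation. Ring A closes as a six-membered 1,4-cyclohexadiene by intermolecular two-bond annulation (C5–C6 leading, C3a–C4 lagging), which leaves C7=C7a conjugated with C1=O and C4=C5 conjugated with the formyl group. The selectivity that matters is regiochemical (formyl at C4, para to the C7 methyl): the leading bond to the β-carbon of the strongly electrophilic ynal should form at the unhindered C6 methylene, because the charge then develops on the allyl unit C7–C7a–C3a with the methyl on one terminus, the C3 alkyl on the other and the carbonyl on the nodal centre, whereas bonding first at C3a means attack at a carbon next to the quaternary C3 and places charge on C7a beside the carbonyl, so sterics, the para-directing C7 methyl and the ortho-directing C3 substituent together should outweigh the opposing pull of the C1 acyl group. The one new stereocentre, C3a, is controlled by the resident C2 and C3 centres, since the dienophile approaches the ring face that bears only the small C3 hydroxyl, anti to the C3 methyl and the C2 azulenyl, and an O–H···O=CH hydrogen bond available only in this orientation should reinforce both face and regiochemistry; the centre is erased in step 7, so an epimer would do no harm. Chemoselectivity rests on the blocked C1 and C3 positions of the guaiazulene (azulene–alkyne cycloaddition needs far higher temperature), on neutral conditions that keep the β-hydroxy ketone from losing water and the hydroxyl from oxa-Michael addition, and on excess dienophile with BHT to outrun diene dimerisation and ynal polymerisation. Because the diene carries an acceptor it needs heat, and the choice of the most reactive mono-activated alkyne keeps that heat moderate.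

**Step 7**
Reactants: 12 rac-(2S,3R,3aR)-2-(guaiazulen-3-yl)-3-hydroxy-3,7-dimethyl-1-oxo-2,3,3a,6-tetrahydro-1H-indene-4-carbaldehyde
Product: 13 rac-(2S,3S)-2-(guaiazulen-3-yl)-3-hydroxy-3,7-dimethyl-1-oxo-2,3-dihydro-1H-indene-4-carbaldehyde (OH trans to azulenyl)
Conditions: activated MnO2 (15 equiv), CH2Cl2, rt
Reagents that add atoms: none
Why: Oxidative aromatisation of a 1,4-cyclohexadiene, in which the doubly allylic C6–H and C3a–H are removed at room temperature under neutral heterogeneous conditions that spare the tertiary alcohol, the aldehyde and the azulene (quinones of high potential would attack its C1 methyl); C3a is erased, C2 and C3 are untouched, and the C3 hydroxyl is kept as the latent C2=C3 unsaturation.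

**Step 8**
Reactants: 13 rac-(2S,3S)-2-(guaiazulen-3-yl)-3-hydroxy-3,7-dimethyl-1-oxo-2,3-dihydro-1H-indene-4-carbaldehyde
Product: 14 2-(guaiazulen-3-yl)-3,7-dimethyl-1-oxo-1H-indene-4-carbaldehyde (target)
Conditions: p-TsOH·H2O (10 mol %), 4 Å MS, toluene, 60 °C
Reagents that add atoms: none
Why: Acid-catalysed aldol-type dehydration of a β-hydroxy ketone through the C1 enol, which under equilibrating conditions should give the tetrasubstituted C2=C3 enone conjugated with carbonyl, arene and azulene (azulene protonation is reversible, and any retro-aldol opening recloses to the same indenone); the last two stereocentres are erased.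

**Compound list**
1 | guaiazulene (7-isopropyl-1,4-dimethylazulene) | CC(C)c1ccc(C)c2ccc(C)c2c1 | starting material
2 | N,N-dimethyl(guaiazulen-3-yl)methaniminium dichlorophosphate | C[N+](C)=Cc1cc(C)c2cc(C(C)C)ccc(C)c1-2.[O-]P(=O)(Cl)Cl | intermediate
3 | guaiazulene-3-carbaldehyde (5-isopropyl-3,8-dimethylazulene-1-carbaldehyde) | O=Cc1cc(C)c2cc(C(C)C)ccc(C)c1-2 | intermediate
4 | 2-methylfuran | Cc1ccco1 | starting material
5 | 5-methyl-2-furyllithium | [Li]c1ccc(C)o1 | intermediate
6 | rac-(guaiazulen-3-yl)(5-methylfuran-2-yl)methanol | OC(c1ccc(C)o1)c1cc(C)c2cc(C(C)C)ccc(C)c1-2 | intermediate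
7 | rac-(4R,5S)-5-(guaiazulen-3-yl)-4-hydroxy-4-methylcyclopent-2-en-1-one, OH trans to azulenyl | C1=C[C@@](C)(O)[C@H](c2cc(C)c3cc(C(C)C)ccc(C)c2-3)C1=O | intermediate
8 | rac-(4S,5S)-5-(guaiazulen-3-yl)-4-hydroxy-2-iodo-4-methylcyclopent-2-en-1-one, OH trans to azulenyl | IC1=C[C@@](C)(O)[C@H](c2cc(C)c3cc(C(C)C)ccc(C)c2-3)C1=O | intermediate
9 | tributyl(prop-1-en-2-yl)stannane | C=C(C)[Sn](CCCC)(CCCC)CCCC | starting material
10 | rac-(4R,5S)-5-(guaiazulen-3-yl)-4-hydroxy-4-methyl-2-(prop-1-en-2-yl)cyclopent-2-en-1-one, OH trans to azulenyl | C=C(C)C1=C[C@@](C)(O)[C@H](c2cc(C)c3cc(C(C)C)ccc(C)c2-3)C1=O | intermediate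
11 | propynal | C#CC=O | starting material
12 | rac-(2S,3R,3aR)-2-(guaiazulen-3-yl)-3-hydroxy-3,7-dimethyl-1-oxo-2,3,3a,6-tetrahydro-1H-indene-4-carbaldehyde, C3a–H cis to azulenyl and C3 methyl | O=CC1=CCC(C)=C2C(=O)[C@@H](c3cc(C)c4cc(C(C)C)ccc(C)c3-4)[C@](C)(O)[C@H]12 | intermediate
13 | rac-(2S,3S)-2-(guaiazulen-3-yl)-3-hydroxy-3,7-dimethyl-1-oxo-2,3-dihydro-1H-indene-4-carbaldehyde, OH trans to azulenyl | O=Cc1ccc(C)c2C(=O)[C@@H](c3cc(C)c4cc(C(C)C)ccc(C)c3-4)[C@](C)(O)c12 | intermediate
14 | 2-(guaiazulen-3-yl)-3,7-dimethyl-1-oxo-1H-indene-4-carbaldehyde | CC1=C(c2cc(C)c3cc(C(C)C)ccc(C)c2-3)C(=O)c2c(C)ccc(C=O)c21 | target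

**Step count**
Total step count: 8. Longest linear sequence: 8 (1 → 14).

**Steps most likely to fail**

*Step 6.* The cycloaddition pairs an acceptor-substituted diene with an acceptor alkyne. It may therefore be slow enough for diene dimerisation and ynal polymerisation to take over. The C1 acyl group on C7a also favours first bonding at C3a, so the regiocontrol exerted by the alkyl groups and by sterics may leak.

The fallback sets out from 10 and comes back at 13.
- Luche reduction (NaBH4, CeCl3·7H2O, MeOH, −40 °C) takes the carbonyl out of conjugation. It should give 5-(guaiazulen-3-yl)-4-methyl-2-(prop-1-en-2-yl)cyclopent-2-ene-1,4-diol F1 (C1 epimers, both usable). This is a 1-isopropenylcyclopentene-type trialkyl diene with a raised HOMO, and dienes of this type are known to place the acceptor next to the ring-fusion carbon.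
- Cycloaddition with 11 (toluene, 40 °C) should then give 2-(guaiazulen-3-yl)-1,3-dihydroxy-3,7-dimethyl-2,3,3a,6-tetrahydro-1H-indene-4-carbaldehyde F2.
- Excess activated MnO2 (CH2Cl2, rt) re-oxidises the allylic C1 carbinol and aromatises ring A in one operation, arriving at 13.

*Step 3.* The azulene stabilises the cation so strongly that capture at the carbinol carbon (ether and oligomer formation) may dominate. Alternatively, the opened chain may tautomerise instead of electrocyclising. Prolonged heating may also transpose the hydroxyl.

The fallback sets out from 6 and comes back at 7. It splits the rearrangement into two known operations with an ionic ring closure.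
- Hydrolytic opening of the furan (dilute aqueous HCl, THF, rt) should give (Z)-1-(guaiazulen-3-yl)hex-3-ene-2,5-dione F3.
- A short intramolecular aldol addition (dilute aqueous Na2CO3, dioxane, 0 °C) lets the azulenyl-activated C1 methylene add to the C5 methyl ketone, a known entry to 4-hydroxycyclopentenones.
- This should give 7 beside its epimer, cis-5-(guaiazulen-3-yl)-4-hydroxy-4-methylcyclopent-2-en-1-one F4. F4 is separated and re-equilibrated under the same reversible aldol conditions.

*Step 4.* Electrophilic iodine may attack or oxidise the electron-rich azulene. Pyridine may also start enolisation at C5, with loss or transposition of the C4 hydroxyl.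

The fallback sets out from 3 and comes back at 10. It brings the halogen in with the furan, so no electrophilic halogen ever meets the azulene.
- Purchased 2-bromo-5-methylfuran F5 is treated with LDA (THF, −78 °C). The known halogen dance should deliver 3-bromo-5-methyl-2-furyllithium F6.
- F6 adds to 3 to give (3-bromo-5-methylfuran-2-yl)(guaiazulen-3-yl)methanol F7.
- Piancatelli rearrangement under the conditions of step 3 maps furan C3 onto enone C2. It should give 2-bromo-5-(guaiazulen-3-yl)-4-hydroxy-4-methylcyclopent-2-en-1-one F8 (OH trans to azulenyl).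
- Stille coupling of F8 with 9 under the conditions of step 5 (50 °C) gives 10.

**Further compounds**
F1 | step 6 | 5-(guaiazulen-3-yl)-4-methyl-2-(prop-1-en-2-yl)cyclopent-2-ene-1,4-diol (racemic, C1 epimers) | C=C(C)C1=C[C@@](C)(O)[C@H](c2cc(C)c3cc(C(C)C)ccc(C)c2-3)C1O
F2 | step 6 | 2-(guaiazulen-3-yl)-1,3-dihydroxy-3,7-dimethyl-2,3,3a,6-tetrahydro-1H-indene-4-carbaldehyde (racemic, C1 epimers) | O=CC1=CCC(C)=C2C(O)[C@@H](c3cc(C)c4cc(C(C)C)ccc(C)c3-4)[C@](C)(O)[C@H]12
F3 | step 3 | (Z)-1-(guaiazulen-3-yl)hex-3-ene-2,5-dione | CC(=O)/C=C\C(=O)Cc1cc(C)c2cc(C(C)C)ccc(C)c1-2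
F4 | step 3 | cis-5-(guaiazulen-3-yl)-4-hydroxy-4-methylcyclopent-2-en-1-one (racemic, OH cis to azulenyl) | C1=C[C@](C)(O)[C@H](c2cc(C)c3cc(C(C)C)ccc(C)c2-3)C1=O
F5 | step 4 | 2-bromo-5-methylfuran (purchased) | Cc1ccc(Br)o1
F6 | step 4 | 3-bromo-5-methyl-2-furyllithium | [Li]c1oc(C)cc1Br
F7 | step 4 | (3-bromo-5-methylfuran-2-yl)(guaiazulen-3-yl)methanol (racemic) | OC(c1oc(C)cc1Br)c1cc(C)c2cc(C(C)C)ccc(C)c1-2
F8 | step 4 | 2-bromo-5-(guaiazulen-3-yl)-4-hydroxy-4-methylcyclopent-2-en-1-one (racemic, OH trans to azulenyl) | BrC1=C[C@@](C)(O)[C@H](c2cc(C)c3cc(C(C)C)ccc(C)c2-3)C1=O
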